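Ring C of the chroman is disconnected at O1–C8a and C4–C4a. In ring A, O1 (on C8a) lies para to the C6 oxygen and C4 sits on the neighbouring carbon C4a, so ring A can be carried as a vanillin-type 4-alkyl-2-methoxyphenol. One operation builds the pyran ring and restores the arene: hypervalent-iodine dearomatisation of that phenol, capture of its para carbon by the chain hydroxyl (spiro-tetrahydrofuran), and an acid-driven 1,2-shift of the benzylic CH2. The precursor is an open-chain (S)-2,3-diarylpropan-1-ol whose ring B carries its future quinone oxygen as a benzyl ether. The C3 stereocentre is set beforehand by asymmetric hydrogenation and only rides through.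

Key step: step 7

Remarks and assumptions (chemistry)
- The target is taken as drawn, with C3 = S. Ring A is the benzo ring of the chroman, ring C its dihydropyran ring, ring B the pendant ring that ends as the quinone (primed locants). At the carbon that becomes C3 the CIP order (CH2O or CO2H > aryl > CH2Ar > H) is the same in compounds 8 to 14, so the descriptor stays S throughout.
- Precursor 9 and chromanol 11 are kept with the benzyl ether on ring B: it leaves ring A as the only free phenol in step 7, survives hydride, PhI(OAc)2, BF3 and base, and its removal uncovers exactly the phenol needed for the last oxidation. The ring-A phenol travels as the acetate that the Perkin step installs anyway and that the hydride step removes.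
- Step 5: the ligand enantiomer that delivers the (S)-acid is the one meant and is chosen by trial.

Step 1
Reactants: 1 2-hydroxy-3,4-dimethoxybenzaldehyde
Product: 2 2-(benzyloxy)-3,4-dimethoxybenzaldehyde
Conditions: BnBr (1.1 equiv), K2CO3, DMF, 60 °C
Reagents that add atoms: benzyl bromide, BrCc1ccccc1
Why: Williamson ether synthesis: the phenoxide, freed from its hydrogen bond to the aldehyde by K2CO3 in warm DMF, displaces bromide from benzyl bromide, and nothing else in 1 can be alkylated.

Step 2
Reactants: 2 2-(benzyloxy)-3,4-dimethoxybenzaldehyde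
Product: 4 2-[2-(benzyloxy)-3,4-dimethoxyphenyl]acetonitrile, via tosylvinyl formamide 3 (not isolated)
Conditions: TosMIC (1.1 equiv), t-BuOK (2.2 equiv), DME, −40 °C; then MeOH, reflux
Reagents that add atoms: p-toluenesulfonylmethyl isocyanide (TosMIC), Cc1ccc(cc1)S(=O)(=O)C[N+]#[C-]
Why: Van Leusen reductive cyanation: the TosMIC anion adds to the aldehyde and the oxazoline opens to formamide 3, which methoxide deformylates; loss of sulfinate and tautomerisation of the ketenimine leave the former aldehyde carbon as the benzylic CH2 of the nitrile.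

Step 3
Reactants: 4 2-[2-(benzyloxy)-3,4-dimethoxyphenyl]acetonitrile
Product: 5 2-[2-(benzyloxy)-3,4-dimethoxyphenyl]acetic acid
Conditions: KOH, EtOH/H2O, reflux; then HCl (aq) to pH 2
Reagents that add atoms: water, O; potassium hydroxide, [K+].[OH-]
Why: Base hydrolysis of the nitrile through the primary amide to the carboxylate, which acid sets free; aryl benzyl and methyl ethers are inert to hot hydroxide.

Step 4
Reactants: 5 2-[2-(benzyloxy)-3,4-dimethoxyphenyl]acetic acid; 6 vanillin
Product: 7 (2E)-3-[4-(acetyloxy)-3-methoxyphenyl]-2-[2-(benzyloxy)-3,4-dimethoxyphenyl]prop-2-enoic acid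
Conditions: Ac2O, Et3N, 110 °C; aq. HCl work-up
Reagents that add atoms: acetic anhydride, CC(=O)OC(C)=O
Why: Perkin condensation (Oglialoro variant): the enolate of the mixed anhydride of 5 adds to the aldehyde and acetate is eliminated to give the E acid with the two aryl groups cis, while the phenol of vanillin is acetylated in the same pot and thereby masked.

Step 5
Reactants: 7 (2E)-3-[4-(acetyloxy)-3-methoxyphenyl]-2-[2-(benzyloxy)-3,4-dimethoxyphenyl]prop-2-enoic acid
Product: 8 (2S)-3-[4-(acetyloxy)-3-methoxyphenyl]-2-[2-(benzyloxy)-3,4-dimethoxyphenyl]propanoic acid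
Conditions: H2 (6 atm), [Ir(cod)(L)]BArF (1 mol %), Et3N (0.5 equiv), MeOH, rt; L = the enantiomer of 7-[bis(3,5-di-tert-butylphenyl)phosphanyl]-7'-(4-benzyl-4,5-dihydro-1,3-oxazol-2-yl)-1,1'-spirobiindane (spiro axis and oxazoline centre of like configuration) that gives the (2S) product, BArF = B[3,5-(CF3)2C6H3]4
Reagents that add atoms: none
Why: Carboxylate-directed asymmetric hydrogenation of an α-arylcinnamic acid by a cationic iridium spiro phosphine–oxazoline complex: the bound carboxylate holds the olefin in the chiral pocket, which decides the face of hydrogen delivery and so sets C2 (the later C3) as S, and this homogeneous catalyst should leave the benzyl ether and, in the carboxylate-buffered medium, the aryl acetate alone.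

Step 6
Reactants: 8 (2S)-3-[4-(acetyloxy)-3-methoxyphenyl]-2-[2-(benzyloxy)-3,4-dimethoxyphenyl]propanoic acid
Product: 9 (2S)-2-[2-(benzyloxy)-3,4-dimethoxyphenyl]-3-(4-hydroxy-3-methoxyphenyl)propan-1-ol
Conditions: LiAlH4 (4 equiv), THF, 0 to 50 °C; cold 1 M HCl work-up
Reagents that add atoms: none
Why: Hydride reduction: LiAlH4 takes the carboxylate to the primary alcohol and cleaves the aryl acetate in the same operation, and the stereocentre cannot epimerise because the carboxylate formed first does not enolise.

Step 7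
Reactants: 9 (2S)-2-[2-(benzyloxy)-3,4-dimethoxyphenyl]-3-(4-hydroxy-3-methoxyphenyl)propan-1-ol
Product: 11 (3S)-3-[2-(benzyloxy)-3,4-dimethoxyphenyl]-7-methoxychroman-6-ol, via spirodienone 10 (not isolated)
Conditions: PhI(OAc)2 (1.05 equiv), MeCN, 0 °C, 0.02 M; aq. NaHCO3/Na2S2O3 wash; then BF3·OEt2 (0.5 equiv), CH2Cl2, −40 to 0 °C
Reagents that add atoms: none
Why: Exchange of acetate for the phenol at iodine and loss of PhI make ring A a phenoxenium equivalent, which the primary hydroxyl traps at the para (ipso) carbon to give spirodienone 10 (O1–C8a bond); BF3 then binds the dienone oxygen, the CH2 group (C4) shifts from the spiro carbon to the neighbouring ring carbon (C4–C4a bond) while the charge left on C8a is held as an oxocarbenium ion, and loss of a proton re-aromatises to the chromanol. Both halves are known reaction types, namely hypervalent-iodine spiroetherification of 4-(3-hydroxypropyl)phenols and the acid-promoted dienone–phenol rearrangement of 1-oxaspiro[4.5]deca-6,9-dien-8-ones to chroman-6-ols. Ring C is closed first as a five-membered ring by a 5-exo spirocyclisation on oxygen and is then enlarged to the six-membered pyran by the 1,2-alkyl shift. No lasting stereocentre is created (the spiro carbon becomes aromatic C8a), and C3, which carries neither a migrating nor an acidic bond, is carried through unchanged. The oxidation should touch ring A only, because it is the sole free phenol, ring B is fully etherified and its one carbon within reach (C6', para to the twisted 3'-methoxy group) is a poor nucleophile, and high dilution disfavours intermolecular capture. The shift has to go to the ring carbon remote from the methoxy group, which is the unhindered β-carbon of the unsubstituted and more electrophilic enone half; if oxygen migrated there instead of carbon, the 7-hydroxy-6-methoxy isomer would form, which step 8 turns into the same compound 12.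

Step 8
Reactants: 11 (3S)-3-[2-(benzyloxy)-3,4-dimethoxyphenyl]-7-methoxychroman-6-ol
Product: 12 (3S)-3-[2-(benzyloxy)-3,4-dimethoxyphenyl]-6,7-dimethoxychroman
Conditions: MeI, K2CO3, acetone, reflux
Reagents that add atoms: iodomethane, CI
Why: Williamson O-methylation of the only free phenol in the molecule.

Step 9
Reactants: 12 (3S)-3-[2-(benzyloxy)-3,4-dimethoxyphenyl]-6,7-dimethoxychroman
Product: 13 6-[(3S)-6,7-dimethoxychroman-3-yl]-2,3-dimethoxyphenol
Conditions: H2 (1 atm), 10% Pd/C, EtOAc/EtOH, rt
Reagents that add atoms: none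
Why: Catalytic hydrogenolysis of the aryl benzyl ether; the chroman has no benzylic C–O bond (C4 bears no oxygen and C2–O1 is not benzylic), so ring C, C3 and the methyl ethers should be untouched.

Step 10
Reactants: 13 6-[(3S)-6,7-dimethoxychroman-3-yl]-2,3-dimethoxyphenol
Product: 14 5-[(3S)-6,7-dimethoxychroman-3-yl]-2,3-dimethoxycyclohexa-2,5-diene-1,4-dione
Conditions: (KSO3)2NO (2.5 equiv), KH2PO4 (aq), acetone/H2O, rt
Reagents that add atoms: potassium nitrosodisulfonate (Fremy's salt), [K+].[K+].[O]N(S(=O)(=O)[O-])S(=O)(=O)[O-]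
Why: Teuber oxidation: one nitrosodisulfonate radical abstracts the phenolic hydrogen, a second bonds through oxygen to the free para carbon (C5' of ring B) and loss of imidodisulfonate gives the para-quinone; ring A has no free phenol and is not attacked, and the near-neutral buffer leaves C3 alone.

Compound list
1 | 2-hydroxy-3,4-dimethoxybenzaldehyde | COc1ccc(C=O)c(O)c1OC | starting material
2 | 2-(benzyloxy)-3,4-dimethoxybenzaldehyde | COc1ccc(C=O)c(OCc2ccccc2)c1OC | intermediate
3 | N-{2-[2-(benzyloxy)-3,4-dimethoxyphenyl]-1-[(4-methylphenyl)sulfonyl]ethenyl}formamide (potassium salt in the flask, olefin geometry not defined) | O=CNC(=Cc1ccc(OC)c(OC)c1OCc1ccccc1)S(=O)(=O)c1ccc(C)cc1 | intermediate (not isolated)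
4 | 2-[2-(benzyloxy)-3,4-dimethoxyphenyl]acetonitrile | COc1ccc(CC#N)c(OCc2ccccc2)c1OC | intermediate
5 | 2-[2-(benzyloxy)-3,4-dimethoxyphenyl]acetic acid | COc1ccc(CC(=O)O)c(OCc2ccccc2)c1OC | intermediate
6 | vanillin (4-hydroxy-3-methoxybenzaldehyde) | COc1cc(C=O)ccc1O | starting material
7 | (2E)-3-[4-(acetyloxy)-3-methoxyphenyl]-2-[2-(benzyloxy)-3,4-dimethoxyphenyl]prop-2-enoic acid | OC(=O)/C(=C/c1ccc(OC(C)=O)c(OC)c1)c1ccc(OC)c(OC)c1OCc1ccccc1 | intermediate
8 | (2S)-3-[4-(acetyloxy)-3-methoxyphenyl]-2-[2-(benzyloxy)-3,4-dimethoxyphenyl]propanoic acid | COc1ccc([C@@H](C(=O)O)Cc2ccc(OC(C)=O)c(OC)c2)c(OCc2ccccc2)c1OC | intermediate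
9 | (2S)-2-[2-(benzyloxy)-3,4-dimethoxyphenyl]-3-(4-hydroxy-3-methoxyphenyl)propan-1-ol | COc1ccc([C@@H](CO)Cc2ccc(O)c(OC)c2)c(OCc2ccccc2)c1OC | intermediate (precursor of the key step)
10 | (3S)-3-[2-(benzyloxy)-3,4-dimethoxyphenyl]-7-methoxy-1-oxaspiro[4.5]deca-6,9-dien-8-one (both epimers at spiro carbon C5) | COC1=CC2(C=CC1=O)C[C@H](CO2)c1ccc(OC)c(OC)c1OCc1ccccc1 | intermediate (not isolated)
11 | (3S)-3-[2-(benzyloxy)-3,4-dimethoxyphenyl]-7-methoxychroman-6-ol | COc1ccc([C@H]2COc3cc(OC)c(O)cc3C2)c(OCc2ccccc2)c1OC | intermediate (product of the key step)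
12 | (3S)-3-[2-(benzyloxy)-3,4-dimethoxyphenyl]-6,7-dimethoxychroman | COc1ccc([C@H]2COc3cc(OC)c(OC)cc3C2)c(OCc2ccccc2)c1OC | intermediate
13 | 6-[(3S)-6,7-dimethoxychroman-3-yl]-2,3-dimethoxyphenol | COc1ccc([C@H]2COc3cc(OC)c(OC)cc3C2)c(O)c1OC | intermediate
14 | 5-[(3S)-6,7-dimethoxychroman-3-yl]-2,3-dimethoxycyclohexa-2,5-diene-1,4-dione | COC1=C(OC)C(=O)C([C@H]2COc3cc(OC)c(OC)cc3C2)=CC1=O | target

Total step count: 10
Longest linear sequence: 10 steps (1 to 14; vanillin 6 enters at step 4)

Steps most likely to fail

1. Step 7. The alkyl shift may run toward the methoxy-bearing side of the dienone, or the dearomatised ring may be captured by ring B or by acetate and re-aromatise without ring enlargement. The fallback makes O1–C8a by palladium-catalysed aryl ether formation on a ring A that carries bromine at the future C8a. It sets out from acid 5. Perkin condensation under the step-4 conditions with commercial 2-bromo-4,5-dimethoxybenzaldehyde should give (2E)-2-[2-(benzyloxy)-3,4-dimethoxyphenyl]-3-(2-bromo-4,5-dimethoxyphenyl)prop-2-enoic acid F1. The step-5 hydrogenation should give (2S)-2-[2-(benzyloxy)-3,4-dimethoxyphenyl]-3-(2-bromo-4,5-dimethoxyphenyl)propanoic acid F2. BH3·SMe2 in THF, which spares the aryl bromide, should give (2S)-2-[2-(benzyloxy)-3,4-dimethoxyphenyl]-3-(2-bromo-4,5-dimethoxyphenyl)propan-1-ol F3. Pd(OAc)2, 2-(di-tert-butylphosphino)-1,1'-binaphthyl and Cs2CO3 in toluene at 80 °C then close ring C by intramolecular C–O coupling. The fallback comes back to the route at compound 12, so steps 6 to 8 are not needed.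

2. Step 5. Facial selectivity may be poor or turnover slow, because the ortho-benzyloxy group twists the α-aryl ring out of the olefin plane. The fallback sets the stereocentre by auxiliary-controlled enolate alkylation; it sets out from acid 5 and vanillin 6 and comes back at compound 9. Acid 5 is activated with PivCl/Et3N and acylates lithiated (S)-4-benzyloxazolidin-2-one to give (4S)-4-benzyl-3-{[2-(benzyloxy)-3,4-dimethoxyphenyl]acetyl}-1,3-oxazolidin-2-one F4. Vanillin 6 is converted by PivCl/Et3N into 4-formyl-2-methoxyphenyl pivalate F5, by NaBH4 in MeOH at 0 °C into 4-(hydroxymethyl)-2-methoxyphenyl pivalate F6, and by PBr3 in CH2Cl2 into 4-(bromomethyl)-2-methoxyphenyl pivalate F7. The sodium Z-enolate of F4 (NaN(SiMe3)2, THF, −78 °C) should be alkylated by F7 on the face away from the benzyl group of the auxiliary. This should give (4S)-4-benzyl-3-{(2S)-2-[2-(benzyloxy)-3,4-dimethoxyphenyl]-3-[3-methoxy-4-(pivaloyloxy)phenyl]propanoyl}-1,3-oxazolidin-2-one F8. LiAlH4 in THF at 0 °C then removes auxiliary and pivalate together and delivers 9.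

3. Step 2. The oxazoline intermediate of this hindered, electron-rich aldehyde may be diverted to the aromatic oxazole, or deformylation may stay incomplete. The fallback homologates by olefination and oxidation; it sets out from aldehyde 2 and comes back at acid 5, so step 3 is not needed. Wittig reaction with Ph3P=CHOMe (from (methoxymethyl)triphenylphosphonium chloride and t-BuOK, THF, 0 °C) should give 2-(benzyloxy)-3,4-dimethoxy-1-(2-methoxyethenyl)benzene F9 as an E/Z mixture. Hydrolysis with 2 M HCl in THF should give [2-(benzyloxy)-3,4-dimethoxyphenyl]acetaldehyde F10. Pinnick oxidation (NaClO2, NaH2PO4, 2-methyl-2-butene, t-BuOH/H2O) then gives 5.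

Further compounds
F1 | step 7 | (2E)-2-[2-(benzyloxy)-3,4-dimethoxyphenyl]-3-(2-bromo-4,5-dimethoxyphenyl)prop-2-enoic acid | OC(=O)/C(=C/c1cc(OC)c(OC)cc1Br)c1ccc(OC)c(OC)c1OCc1ccccc1
F2 | step 7 | (2S)-2-[2-(benzyloxy)-3,4-dimethoxyphenyl]-3-(2-bromo-4,5-dimethoxyphenyl)propanoic acid | COc1ccc([C@@H](C(=O)O)Cc2cc(OC)c(OC)cc2Br)c(OCc2ccccc2)c1OC
F3 | step 7 | (2S)-2-[2-(benzyloxy)-3,4-dimethoxyphenyl]-3-(2-bromo-4,5-dimethoxyphenyl)propan-1-ol | COc1ccc([C@@H](CO)Cc2cc(OC)c(OC)cc2Br)c(OCc2ccccc2)c1OC
F4 | step 5 | (4S)-4-benzyl-3-{[2-(benzyloxy)-3,4-dimethoxyphenyl]acetyl}-1,3-oxazolidin-2-one | COc1ccc(CC(=O)N2[C@@H](Cc3ccccc3)COC2=O)c(OCc2ccccc2)c1OC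
F5 | step 5 | 4-formyl-2-methoxyphenyl pivalate | COc1cc(C=O)ccc1OC(=O)C(C)(C)C
F6 | step 5 | 4-(hydroxymethyl)-2-methoxyphenyl pivalate | COc1cc(CO)ccc1OC(=O)C(C)(C)C
F7 | step 5 | 4-(bromomethyl)-2-methoxyphenyl pivalate | COc1cc(CBr)ccc1OC(=O)C(C)(C)C
F8 | step 5 | (4S)-4-benzyl-3-{(2S)-2-[2-(benzyloxy)-3,4-dimethoxyphenyl]-3-[3-methoxy-4-(pivaloyloxy)phenyl]propanoyl}-1,3-oxazolidin-2-one | COc1ccc([C@H](Cc2ccc(OC(=O)C(C)(C)C)c(OC)c2)C(=O)N2[C@@H](Cc3ccccc3)COC2=O)c(OCc2ccccc2)c1OC
F9 | step 2 | 2-(benzyloxy)-3,4-dimethoxy-1-(2-methoxyethenyl)benzene (E/Z mixture) | COC=Cc1ccc(OC)c(OC)c1OCc1ccccc1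
F10 | step 2 | [2-(benzyloxy)-3,4-dimethoxyphenyl]acetaldehyde | O=CCc1ccc(OC)c(OC)c1OCc1ccccc1
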